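The oxolane (ring B: O1, C2 bearing aryl ring A, C3 bearing CH2OH, C4 bearing the carbinol arm to aryl ring C, C5H2) is disconnected at O1–C5 and C4–C5. C5 is the only ring carbon without a substituent and sits between O1 and C4, so it is brought in as formaldehyde. The precursor is an acyclic (E)-styrenyl homoallylic alcohol whose C2 and C3 centres come from an auxiliary-controlled anti-aldol. In one operation its oxocarbenium ion is attacked by the styrene (oxonium–Prins): ring B closes, C4 is set, and the benzylic cation on the C4 arm is captured by the C3 acetoxymethyl group, which sets the carbinol centre.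

Key step: step 6

Assumption: the MgCl2-catalysed aldol of the (S)-4-benzyl imide is taken to follow the chelate-controlled facial sense of its propionyl analogue (aldehyde adds to the enolate face away from the benzyl group); were the sense opposite, the (R)-auxiliary would be used with no other change.

Step 1
Reactants: 1 (S)-4-benzyloxazolidin-2-one; 2 but-3-enoic acid
Product: 5 (S)-4-benzyl-3-(but-3-enoyl)oxazolidin-2-one, via but-3-enoyl chloride 3 (not isolated), via lithium oxazolidinide 4 (not isolated)
Conditions: 2, (COCl)2, DMF (cat.), CH2Cl2, 0 °C to rt, evaporate; 1, n-BuLi, THF, −78 °C; add 3, −78 °C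
Reagents that add atoms: none
Why: N-acylation of the lithiated oxazolidinone by the acid chloride is fast at −78 °C, which should keep the β,γ-double bond out of conjugation, and no stereocentre is formed.

Step 2
Reactants: 5 (S)-4-benzyl-3-(but-3-enoyl)oxazolidin-2-one; 6 4-formyl-2-methoxyphenyl acetate
Product: 7 (4S)-3-[(2R,3S)-3-(4-acetoxy-3-methoxyphenyl)-2-ethenyl-3-(trimethylsilyloxy)propanoyl]-4-benzyloxazolidin-2-one
Conditions: MgCl2 (0.2 equiv), Et3N, Me3SiCl, EtOAc, 23 °C
Reagents that add atoms: chlorotrimethylsilane, C[Si](C)(C)Cl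
Why: MgCl2-catalysed direct anti-aldol reaction of an N-acyloxazolidinone with a non-enolisable aromatic aldehyde: the chelated (Z)-magnesium enolate reacts at its α-carbon on the face away from the benzyl group, which sets the α-centre (2R) and, through the anti-selective transition state, the silyloxy centre (3S), while silylation of the aldolate turns the catalyst over.

Step 3
Reactants: 7 (4S)-3-[(2R,3S)-3-(4-acetoxy-3-methoxyphenyl)-2-ethenyl-3-(trimethylsilyloxy)propanoyl]-4-benzyloxazolidin-2-one
Product: 8 (1S,2S)-2-ethenyl-1-(4-hydroxy-3-methoxyphenyl)propane-1,3-diol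
Conditions: LiBH4 (excess), THF–MeOH, 0 °C to rt; aq NH4Cl
Reagents that add atoms: none
Why: Reductive cleavage of the N-acyloxazolidinone with LiBH4 should give the primary alcohol and return the auxiliary, the silyl ether and the aryl acetate fall off in the same basic methanolic medium, and neither stereocentre is touched.

Step 4
Reactants: 8 (1S,2S)-2-ethenyl-1-(4-hydroxy-3-methoxyphenyl)propane-1,3-diol
Product: 9 4-[(1S,2S)-2-(acetoxymethyl)-1-hydroxybut-3-en-1-yl]-2-methoxyphenyl acetate
Conditions: Ac2O (2.1 equiv), pyridine, CH2Cl2, −20 °C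
Reagents that add atoms: acetic anhydride, CC(=O)OC(C)=O
Why: Chemoselective O-acetylation, in which the phenol and the primary alcohol should react much faster than the hindered secondary benzylic alcohol next to a branched carbon, which stays free for the key step.

Step 5
Reactants: 9 4-[(1S,2S)-2-(acetoxymethyl)-1-hydroxybut-3-en-1-yl]-2-methoxyphenyl acetate; 10 4-ethenyl-2-methoxyphenyl acetate
Product: 11 4-[(1S,2S,3E)-2-(acetoxymethyl)-4-(4-acetoxy-3-methoxyphenyl)-1-hydroxybut-3-en-1-yl]-2-methoxyphenyl acetate
Conditions: second-generation Grubbs catalyst RuCl2(=CHPh)(H2IMes)(PCy3) (5 mol%), 10 (3 equiv), CH2Cl2, 40 °C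
Reagents that add atoms: none
Why: Olefin cross-metathesis of the terminal alkene with a styrene should give the thermodynamically favoured (E)-alkene with loss of ethene, and the stereocentres are not involved.

Step 6
Reactants: 11 4-[(1S,2S,3E)-2-(acetoxymethyl)-4-(4-acetoxy-3-methoxyphenyl)-1-hydroxybut-3-en-1-yl]-2-methoxyphenyl acetate; 12 formaldehyde (charged as paraformaldehyde)
Product: 15 4-[(2S,3S,4R)-3-(acetoxymethyl)-4-[(S)-(4-acetoxy-3-methoxyphenyl)(hydroxy)methyl]oxolan-2-yl]-2-methoxyphenyl acetate, via oxocarbenium ion 13 (not isolated), via acetoxonium ion 14 (not isolated)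
Conditions: (CH2O)n, Me3SiOTf (1.2 equiv), CH2Cl2, −78 to −40 °C; then sat. aq NaHCO3
Reagents that add atoms: water, O
Why: The alcohol condenses with formaldehyde to oxocarbenium ion 13, whose CH2 carbon is attacked by the proximal carbon of the (E)-styrene (oxonium–Prins cyclisation, the known route from styrenyl homoallylic alcohols and aldehydes to oxolanes), and the benzylic cation so formed is captured by the carbonyl oxygen of the C3 acetoxymethyl group to give acetoxonium ion 14, which the bicarbonate quench hydrolyses to hydroxy acetate 15 (acetyl migration between the two oxygens would be inconsequential because step 7 removes the acetate). Ring B closes by C4–C5 bond formation, exo with respect to the styrene π bond and endo with respect to the O1=C5 oxocarbenium bond, and the temporary seven-membered dioxepanylium ring closes by attack of the ester oxygen on the cation and is opened again on work-up. C4 is controlled by 1,3-allylic strain: C3–H eclipses the alkene and the electrophile, tethered through C2, adds to the alkene face opposite CH2OAc, so the arm ends up trans to CH2OAc on the ring face left free by the cis aryl and CH2OAc groups. The carbinol centre is controlled by the tether: the cation is born from the (E)-alkene with C4–H eclipsing the aryl plane, and the acetate reaching over from C3 through a trans-fused seven-membered ring can only add to the cation face on the C3 side, which gives the (S) configuration. The step needs bond formation at the alkene carbon remote from the arene (five-membered ring and benzylic cation) in preference to six-membered closure or a [3,3] shift of the oxocarbenium ion, which the polarisation of the styrene should secure, and it needs the C2 ether centre to resist ionisation, which the acetoxy group on ring A should secure.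

Step 7
Reactants: 15 4-[(2S,3S,4R)-3-(acetoxymethyl)-4-[(S)-(4-acetoxy-3-methoxyphenyl)(hydroxy)methyl]oxolan-2-yl]-2-methoxyphenyl acetate
Product: 16 4-[(2S,3S,4R)-4-[(S)-hydroxy(4-hydroxy-3-methoxyphenyl)methyl]-3-(hydroxymethyl)oxolan-2-yl]-2-methoxyphenol
Conditions: K2CO3 (cat.), MeOH, 0 °C to rt; then AcOH
Reagents that add atoms: none
Why: Base-catalysed transesterification with methanol should remove the two aryl acetates and the primary acetate without touching the benzylic ether or carbinol centres, giving the target.

Compound list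
1 | (S)-4-benzyloxazolidin-2-one | O=C1N[C@@H](Cc2ccccc2)CO1 | starting material
2 | but-3-enoic acid | OC(=O)CC=C | starting material
3 | but-3-enoyl chloride | ClC(=O)CC=C | intermediate
4 | lithium (S)-4-benzyl-2-oxooxazolidin-3-ide | [Li+].O=C1[N-][C@@H](Cc2ccccc2)CO1 | intermediate
5 | (S)-4-benzyl-3-(but-3-enoyl)oxazolidin-2-one | C=CCC(=O)N1[C@@H](Cc2ccccc2)COC1=O | intermediate
6 | 4-formyl-2-methoxyphenyl acetate (vanillin acetate) | CC(=O)Oc1ccc(C=O)cc1OC | starting material
7 | (4S)-3-[(2R,3S)-3-(4-acetoxy-3-methoxyphenyl)-2-ethenyl-3-(trimethylsilyloxy)propanoyl]-4-benzyloxazolidin-2-one | C=C[C@H]([C@H](O[Si](C)(C)C)c1ccc(OC(C)=O)c(OC)c1)C(=O)N1[C@@H](Cc2ccccc2)COC1=O | intermediate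
8 | (1S,2S)-2-ethenyl-1-(4-hydroxy-3-methoxyphenyl)propane-1,3-diol | C=C[C@@H](CO)[C@H](O)c1ccc(O)c(OC)c1 | intermediate
9 | 4-[(1S,2S)-2-(acetoxymethyl)-1-hydroxybut-3-en-1-yl]-2-methoxyphenyl acetate | C=C[C@@H](COC(C)=O)[C@H](O)c1ccc(OC(C)=O)c(OC)c1 | intermediate
10 | 4-ethenyl-2-methoxyphenyl acetate | C=Cc1ccc(OC(C)=O)c(OC)c1 | starting material
11 | 4-[(1S,2S,3E)-2-(acetoxymethyl)-4-(4-acetoxy-3-methoxyphenyl)-1-hydroxybut-3-en-1-yl]-2-methoxyphenyl acetate | CC(=O)Oc1ccc(/C=C/[C@@H](COC(C)=O)[C@H](O)c2ccc(OC(C)=O)c(OC)c2)cc1OC | intermediate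
12 | formaldehyde (as paraformaldehyde) | C=O | starting material
13 | O-methylidene oxocarbenium ion of 11 | CC(=O)Oc1ccc(/C=C/[C@@H](COC(C)=O)[C@H]([O+]=C)c2ccc(OC(C)=O)c(OC)c2)cc1OC | intermediate
14 | trans-fused 2-methyl-1,3-dioxepan-2-ylium (acetoxonium) ion on the closed oxolane | COc1cc([C@H]3[O+]=C(C)OC[C@H]4[C@@H](c5ccc(OC(C)=O)c(OC)c5)OC[C@H]34)ccc1OC(C)=O | intermediate
15 | 4-[(2S,3S,4R)-3-(acetoxymethyl)-4-[(S)-(4-acetoxy-3-methoxyphenyl)(hydroxy)methyl]oxolan-2-yl]-2-methoxyphenyl acetate | COc1cc([C@@H](O)[C@H]2CO[C@H](c3ccc(OC(C)=O)c(OC)c3)[C@@H]2COC(C)=O)ccc1OC(C)=O | intermediate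
16 | 4-[(2S,3S,4R)-4-[(S)-hydroxy(4-hydroxy-3-methoxyphenyl)methyl]-3-(hydroxymethyl)oxolan-2-yl]-2-methoxyphenol | COc1cc([C@@H](O)[C@H]2CO[C@H](c3ccc(O)c(OC)c3)[C@@H]2CO)ccc1O | target

Total step count: 7. Longest linear sequence: 7 steps (from 1 and 2 to 16).

Steps most likely to fail

Step 6 (key step). The benzylic cation may be captured by triflate or by water at the quench before the acetate reaches it, so that facial control at the carbinol carbon is lost; a [3,3] shift of the oxocarbenium ion is the second concern. The fallback sets the carbinol centre by reduction instead of cation capture. It sets out from crude 15 (both carbinol configurations) and comes back at 15. Oxidation with Dess–Martin periodinane (CH2Cl2, rt) would give the single ketone 4-[(2S,3S,4R)-3-(acetoxymethyl)-4-(4-acetoxy-3-methoxybenzoyl)oxolan-2-yl]-2-methoxyphenyl acetate F1. Reduction with Zn(BH4)2 (Et2O, −20 °C) under chelation between the ketone oxygen and O1 should deliver hydride to the face away from C3 and return 15; the esters are not expected to react.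

Step 2. Under the amine and magnesium conditions the β,γ-double bond of 5 may migrate into conjugation with the imide, or the dienolate may react at its γ-carbon. The fallback locks the alkene in conjugation with the arene before the aldol. It sets out from 5 and comes back at 11, replacing steps 2 to 5. Cross-metathesis of 5 with 10 (same ruthenium catalyst) would give (S)-4-benzyl-3-[(3E)-4-(4-acetoxy-3-methoxyphenyl)but-3-enoyl]oxazolidin-2-one F2, whose styryl double bond has no driving force to migrate. The same MgCl2-catalysed anti-aldol with 6 would give (4S)-3-[(2R,3S,3E)-3,5-bis(4-acetoxy-3-methoxyphenyl)-... silyl ether, named in full as (4S)-3-[(2R)-2-[(S)-(4-acetoxy-3-methoxyphenyl)(trimethylsilyloxy)methyl]-4-(4-acetoxy-3-methoxyphenyl)but-3-enoyl]-4-benzyloxazolidin-2-one F3. LiBH4 in THF–MeOH would give (1S,2S,3E)-2-(hydroxymethyl)-1,4-bis(4-hydroxy-3-methoxyphenyl)but-3-en-1-ol F4. Acetylation of both phenols and the primary alcohol (Ac2O, pyridine, −20 °C) would give 11.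

Step 5. Metathesis at the allylic-branched alkene may be sluggish, with homodimerisation of 10 and ruthenium hydride-induced double-bond migration taking over. The fallback forms the same bond by palladium-catalysed arylation. It sets out from 9 and comes back at 11. Mizoroki–Heck reaction of 9 with 4-iodo-2-methoxyphenyl acetate (CC(=O)Oc1ccc(I)cc1OC; Pd(OAc)2, Et3N, DMF, 80 °C) should arylate the terminal alkene carbon and give the (E)-styrene 11 directly; this fallback makes no new compound (F0).

Further compounds
F1 | step 6 | 4-[(2S,3S,4R)-3-(acetoxymethyl)-4-(4-acetoxy-3-methoxybenzoyl)oxolan-2-yl]-2-methoxyphenyl acetate | COc1cc(C(=O)[C@H]2CO[C@H](c3ccc(OC(C)=O)c(OC)c3)[C@@H]2COC(C)=O)ccc1OC(C)=O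
F2 | step 2 | (S)-4-benzyl-3-[(3E)-4-(4-acetoxy-3-methoxyphenyl)but-3-enoyl]oxazolidin-2-one | CC(=O)Oc1ccc(/C=C/CC(=O)N2[C@@H](Cc3ccccc3)COC2=O)cc1OC
F3 | step 2 | (4S)-3-[(2R)-2-[(S)-(4-acetoxy-3-methoxyphenyl)(trimethylsilyloxy)methyl]-4-(4-acetoxy-3-methoxyphenyl)but-3-enoyl]-4-benzyloxazolidin-2-one | CC(=O)Oc1ccc(/C=C/[C@H]([C@H](O[Si](C)(C)C)c2ccc(OC(C)=O)c(OC)c2)C(=O)N2[C@@H](Cc3ccccc3)COC2=O)cc1OC
F4 | step 2 | (1S,2S,3E)-2-(hydroxymethyl)-1,4-bis(4-hydroxy-3-methoxyphenyl)but-3-en-1-ol | COc1cc(/C=C/[C@@H](CO)[C@H](O)c2ccc(O)c(OC)c2)ccc1O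
F0 | step 5 | none | none
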